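**Plan**

1. Retrosynthesis: the quinone is carried as its hydroquinone dimethyl ether. The hexaprenyl chain is cut at the C(sp2)–C(sp3) bond between the vinyl CH of the third isoprene unit (counted from the isopropylidene end) and the CH2 next to it, which gives a C14 (E)-alkenyl iodide and an aryl-bearing C16 chain that ends in a 1,3-diene.
2. Enabling feature: in the spacer C(CH3)=CH–CH2–CH2–C(CH3)=CH, the CH2 to be joined is the end carbon of a vinyl group on the next C(CH3)=CH (a 3-methyl-1,3-diene, so 9-BBN puts boron on exactly that carbon). The vinyl CH is the terminal carbon of a terminal alkyne once the methyl branch is taken off (retron of a syn-methylalumination).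
3. Further cuts: the diene goes back to an enal (Wittig) and this to a farnesyl terminus (allylic oxidation); the aryl–CH2 bond to an arylcopper plus (2E,6E)-farnesyl bromide; the alkyne to geranyl bromide plus a silylpropyne; the methyl-bearing benzo ring (ring B) to a Diels–Alder reaction of 2-bromo-6-methylbenzoquinone with piperylene.
4. Forward order: ring A is made as a benzoquinone from a phenol, ring B is annulated and aromatised by loss of HBr and isomerisation to the naphthalenediol, with bromine fixing the place of the peri methyl. The diol is O-methylated directly, then come bromination, farnesylation, chain-end elaboration, fragment union and oxidative unmasking of the quinone.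
5. Stereochemistry: the target has no stereocentre. Three E double bonds are bought with farnesyl and geranyl bromide and never touched, the fourth is set in step 6, the fifth comes from syn-carboalumination of the alkyne, and the coupling keeps it.

Key step: step 10

Assumption: (2E,6E)-farnesyl bromide, (E)-geranyl bromide and (E)-piperylene are used as geometrically pure commercial materials; locants of the naphthalene core change between compounds only through the numbering rules, the substitution pattern stays the same.

**Route**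

Step 1
Reactants: 1 2-bromo-6-methylphenol
Product: 2 2-bromo-6-methylcyclohexa-2,5-diene-1,4-dione
Conditions: (KO3S)2NO (2.2 equiv), KH2PO4, H2O/acetone, 0 °C → rt
Reagents that add atoms: dipotassium nitrosodisulfonate (Fremy's salt), [K+].[K+].[O]N(S(=O)(=O)[O-])S(=O)(=O)[O-]
Why: Teuber oxidation, in which the phenoxyl radical is trapped by a second equivalent of the nitroxide at the free para position and collapses to the para-quinone, both ortho positions being blocked.

Step 2
Reactants: 2 2-bromo-6-methylcyclohexa-2,5-diene-1,4-dione; 3 (E)-penta-1,3-diene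
Product: 6 2,8-dimethylnaphthalene-1,4-diol, via bromo cycloadduct 4 (not isolated), via dihydroquinone 5 (not isolated)
Conditions: 3 (3 equiv), PhMe, 50 °C, sealed vessel, dark; evaporation; then slow addition to Et3N (3 equiv), degassed THF, rt, under argon; degassed aqueous NH4Cl work-up, crude diol kept under argon and used at once
Reagents that add atoms: none
Why: Diels–Alder reaction at the brominated double bond of 2, in which the CH2 terminus of the diene bonds to the unbrominated CH (β to the electron-poor C1 carbonyl, the C4 carbonyl being deactivated by donation from both Br and CH3) and the methyl-bearing terminus to the C–Br carbon, followed by E1cB loss of HBr and amine-mediated prototropic shift of the two ring-B hydrogens of 5 to oxygen, which gives the aromatic diol, an isomer of 5, without any oxidant, so that one oxygen ends up between the ring-A methyl and the peri methyl.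

Step 3
Reactants: 6 2,8-dimethylnaphthalene-1,4-diol
Product: 7 1,4-dimethoxy-2,8-dimethylnaphthalene
Conditions: KOH (powdered), Me2SO4 (3 equiv), n-Bu4NBr (cat.), degassed THF, 0 °C → rt, under argon
Reagents that add atoms: dimethyl sulfate, COS(=O)(=O)OC
Why: Williamson O-methylation of the bis-phenoxide under phase transfer with air kept out, the usual masking of 2-methylnaphthalene-1,4-diols, which takes the diol on at the oxidation level at which step 2 delivers it.

Step 4
Reactants: 7 1,4-dimethoxy-2,8-dimethylnaphthalene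
Product: 8 2-bromo-1,4-dimethoxy-3,5-dimethylnaphthalene
Conditions: Br2 (1.05 equiv), CH2Cl2, 0 °C
Reagents that add atoms: bromine, BrBr
Why: electrophilic aromatic bromination at the only free position of the dimethoxy-substituted ring, ortho to a methoxy group and far more activated than any position of the methyl-bearing benzo ring.

Step 5
Reactants: 8 2-bromo-1,4-dimethoxy-3,5-dimethylnaphthalene; 9 (2E,6E)-1-bromo-3,7,11-trimethyldodeca-2,6,10-triene (farnesyl bromide)
Product: 12 1,4-dimethoxy-3,5-dimethyl-2-[(2E,6E)-3,7,11-trimethyldodeca-2,6,10-trien-1-yl]naphthalene, via aryllithium 10 (not isolated), via arylcopper 11 (not isolated)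
Conditions: n-BuLi, THF, −78 °C; CuBr·SMe2, −78 → −40 °C; 9, −78 → 0 °C
Reagents that add atoms: none
Why: bromine–lithium exchange, transmetalation to copper and copper-mediated SN2 allylic substitution at the primary carbon of the allylic bromide, which keeps the 2E geometry because attack at the γ-carbon would have to build a quaternary centre.

Step 6
Reactants: 12 1,4-dimethoxy-3,5-dimethyl-2-[(2E,6E)-3,7,11-trimethyldodeca-2,6,10-trien-1-yl]naphthalene
Product: 14 (2E,6E,10E)-12-(1,4-dimethoxy-3,5-dimethylnaphthalen-2-yl)-2,6,10-trimethyldodeca-2,6,10-trienal, via allylic alcohol 13 (not isolated)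
Conditions: SeO2 (cat.), salicylic acid (cat.), t-BuOOH, CH2Cl2, 0 °C → rt; aqueous work-up; then MnO2, CH2Cl2, rt
Reagents that add atoms: selenium dioxide, O=[Se]=O (catalytic carrier of the oxygen atom); tert-butyl hydroperoxide, CC(C)(C)OO (stoichiometric oxygen source)
Why: SeO2-catalysed allylic oxidation (ene reaction, then [2,3]-sigmatropic shift) should attack the E methyl group of the terminal, least hindered trisubstituted double bond to give the E allylic alcohol, which MnO2 oxidises selectively to the enal without changing any double-bond geometry.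

Step 7
Reactants: 14 (2E,6E,10E)-12-(1,4-dimethoxy-3,5-dimethylnaphthalen-2-yl)-2,6,10-trimethyldodeca-2,6,10-trienal
Product: 15 1,4-dimethoxy-3,5-dimethyl-2-[(2E,6E,10E)-3,7,11-trimethyltrideca-2,6,10,12-tetraen-1-yl]naphthalene
Conditions: Ph3PCH3Br, n-BuLi, THF, 0 °C; then 14, −78 °C → rt
Reagents that add atoms: methyltriphenylphosphonium bromide, C[P+](c1ccccc1)(c1ccccc1)c1ccccc1.[Br-]
Why: Wittig methylenation, in which the unstabilised ylide adds 1,2 to the enal and leaves the E trisubstituted double bond untouched, as in the conversion of geranial into its 1,3-diene.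

Step 8
Reactants: 16 (2E)-1-bromo-3,7-dimethylocta-2,6-diene (geranyl bromide); 17 trimethyl(prop-1-yn-1-yl)silane
Product: 20 (5E)-6,10-dimethylundeca-5,9-dien-1-yne, via lithiated silylpropyne 18 (not isolated), via silylated enyne 19 (not isolated)
Conditions: 17, n-BuLi, THF, −78 → −20 °C; 16, −78 °C → rt; then K2CO3 (cat.), MeOH, rt
Reagents that add atoms: none
Why: propargylic lithiation and SN2 alkylation at the primary allylic carbon with retention of the E double bond (the silyl group suppresses allene formation), followed by base-catalysed methanolysis of the C(sp)–Si bond.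

Step 9
Reactants: 20 (5E)-6,10-dimethylundeca-5,9-dien-1-yne
Product: 22 (1E,5E)-1-iodo-2,6,10-trimethylundeca-1,5,9-triene, via alkenylalane 21 (not isolated)
Conditions: AlMe3 (2 equiv), Cp2ZrCl2 (0.25 equiv), CH2Cl2, 0 °C → rt; then I2, THF, −30 → 0 °C
Reagents that add atoms: trimethylaluminium, C[Al](C)C; iodine, II
Why: Zr-catalysed syn-carboalumination (Negishi methylalumination) of the terminal alkyne places CH3 on the internal and Al on the terminal carbon on the same side, and iodinolysis of the C–Al bond with retention gives the E iodide, the isolated trisubstituted double bonds being inert.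

Step 10
Reactants: 15 1,4-dimethoxy-3,5-dimethyl-2-[(2E,6E,10E)-3,7,11-trimethyltrideca-2,6,10,12-tetraen-1-yl]naphthalene; 22 (1E,5E)-1-iodo-2,6,10-trimethylundeca-1,5,9-triene
Product: 24 2-[(2E,6E,10E,14E,18E)-3,7,11,15,19,23-hexamethyltetracosa-2,6,10,14,18,22-hexaen-1-yl]-1,4-dimethoxy-3,5-dimethylnaphthalene, via alkylborane 23 (not isolated)
Conditions: 9-BBN (1.05 equiv), THF, 0 °C → rt; then 22, PdCl2(dppf) (5 mol %), AsPh3, Cs2CO3, DMF/THF/H2O, rt
Reagents that add atoms: none
Why: 9-BBN adds anti-Markovnikov to the monosubstituted vinyl end of the 1,3-diene of 15, so boron sits on the terminal CH2 that has to be joined; oxidative addition of zerovalent palladium into the C–I bond of 22, base-assisted transfer of the primary alkyl group from the borate and reductive elimination then form the C(sp3)–C(sp2) bond. The closest known reaction type is the B-alkyl Suzuki–Miyaura coupling of homoallylic 9-BBN adducts, made from enal-derived terminal 1,3-dienes, with alkenyl iodides. No ring is closed and no stereocentre is formed; the E geometry of 22 is carried over because oxidative addition and reductive elimination both go with retention at the alkenyl carbon. The step needs chemoselectivity among the four C=C bonds of 15 and regioselectivity within the diene, and both follow from the bulk of 9-BBN, which reacts only with the single monosubstituted alkene and leaves the three trisubstituted ones alone. The quinone is present as its dimethyl ether because a quinone would not survive the borane, the base and zerovalent palladium, whereas the dimethoxynaphthalene is inert. β-Hydride elimination from the alkylpalladium intermediate is held back by the wide-bite-angle dppf ligand together with AsPh3 at room temperature.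

Step 11
Reactants: 24 2-[(2E,6E,10E,14E,18E)-3,7,11,15,19,23-hexamethyltetracosa-2,6,10,14,18,22-hexaen-1-yl]-1,4-dimethoxy-3,5-dimethylnaphthalene
Product: 25 2-[(2E,6E,10E,14E,18E)-3,7,11,15,19,23-hexamethyltetracosa-2,6,10,14,18,22-hexaen-1-yl]-3,5-dimethylnaphthalene-1,4-dione
Conditions: (NH4)2Ce(NO3)6 (2.5 equiv), MeCN/H2O/CH2Cl2, 0 °C
Reagents that add atoms: water, O
Why: oxidative demethylation of the para-dimethoxyarene by two equivalents of the tetravalent cerium salt through the arene radical cation and attack of water, the usual unmasking of polyprenyl naphthoquinones, which should leave the isolated trisubstituted alkenes untouched at 0 °C and short reaction time.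

**Compound list**

1 | 2-bromo-6-methylphenol | Cc1cccc(Br)c1O | starting material
2 | 2-bromo-6-methylcyclohexa-2,5-diene-1,4-dione | CC1=CC(=O)C=C(Br)C1=O | intermediate
3 | (E)-penta-1,3-diene (trans-piperylene) | C/C=C/C=C | starting material
4 | 8a-bromo-2,8-dimethyl-4a,5,8,8a-tetrahydronaphthalene-1,4-dione, racemic cis-fused endo adduct with the 8-methyl trans to the 8a-bromine (one enantiomer drawn) | CC1=CC(=O)[C@@H]2CC=C[C@H](C)[C@]2(Br)C1=O | intermediate (not isolated)
5 | 2,8-dimethyl-5,8-dihydronaphthalene-1,4-dione (racemic) | CC1=CC(=O)C2=C(C(C)C=CC2)C1=O | intermediate (not isolated)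
6 | 2,8-dimethylnaphthalene-1,4-diol | Cc1cc(O)c2cccc(C)c2c1O | intermediate
7 | 1,4-dimethoxy-2,8-dimethylnaphthalene | COc1cc(C)c(OC)c2c(C)cccc12 | intermediate
8 | 2-bromo-1,4-dimethoxy-3,5-dimethylnaphthalene | COc1c(Br)c(C)c(OC)c2c(C)cccc12 | intermediate
9 | (2E,6E)-1-bromo-3,7,11-trimethyldodeca-2,6,10-triene (farnesyl bromide) | CC(C)=CCC/C(C)=C/CC/C(C)=C/CBr | starting material
10 | (1,4-dimethoxy-3,5-dimethylnaphthalen-2-yl)lithium | [Li]c1c(C)c(OC)c2c(C)cccc2c1OC | intermediate (not isolated)
11 | (1,4-dimethoxy-3,5-dimethylnaphthalen-2-yl)copper | [Cu]c1c(C)c(OC)c2c(C)cccc2c1OC | intermediate (not isolated)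
12 | 1,4-dimethoxy-3,5-dimethyl-2-[(2E,6E)-3,7,11-trimethyldodeca-2,6,10-trien-1-yl]naphthalene | CC(C)=CCC/C(C)=C/CC/C(C)=C/Cc1c(C)c(OC)c2c(C)cccc2c1OC | intermediate
13 | (2E,6E,10E)-12-(1,4-dimethoxy-3,5-dimethylnaphthalen-2-yl)-2,6,10-trimethyldodeca-2,6,10-trien-1-ol | OC/C(C)=C/CC/C(C)=C/CC/C(C)=C/Cc1c(C)c(OC)c2c(C)cccc2c1OC | intermediate (not isolated)
14 | (2E,6E,10E)-12-(1,4-dimethoxy-3,5-dimethylnaphthalen-2-yl)-2,6,10-trimethyldodeca-2,6,10-trienal | O=C/C(C)=C/CC/C(C)=C/CC/C(C)=C/Cc1c(C)c(OC)c2c(C)cccc2c1OC | intermediate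
15 | 1,4-dimethoxy-3,5-dimethyl-2-[(2E,6E,10E)-3,7,11-trimethyltrideca-2,6,10,12-tetraen-1-yl]naphthalene | C=C/C(C)=C/CC/C(C)=C/CC/C(C)=C/Cc1c(C)c(OC)c2c(C)cccc2c1OC | intermediate
16 | (2E)-1-bromo-3,7-dimethylocta-2,6-diene (geranyl bromide) | CC(C)=CCC/C(C)=C/CBr | starting material
17 | trimethyl(prop-1-yn-1-yl)silane | CC#C[Si](C)(C)C | starting material
18 | [3-(trimethylsilyl)prop-2-yn-1-yl]lithium | [Li]CC#C[Si](C)(C)C | intermediate (not isolated)
19 | [(5E)-6,10-dimethylundeca-5,9-dien-1-yn-1-yl]trimethylsilane | CC(C)=CCC/C(C)=C/CCC#C[Si](C)(C)C | intermediate (not isolated)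
20 | (5E)-6,10-dimethylundeca-5,9-dien-1-yne | CC(C)=CCC/C(C)=C/CCC#C | intermediate
21 | dimethyl[(1E,5E)-2,6,10-trimethylundeca-1,5,9-trien-1-yl]alane | CC(C)=CCC/C(C)=C/CC/C(C)=C/[Al](C)C | intermediate (not isolated)
22 | (1E,5E)-1-iodo-2,6,10-trimethylundeca-1,5,9-triene | CC(C)=CCC/C(C)=C/CC/C(C)=C/I | intermediate
23 | 9-[(3E,7E,11E)-13-(1,4-dimethoxy-3,5-dimethylnaphthalen-2-yl)-3,7,11-trimethyltrideca-3,7,11-trien-1-yl]-9-borabicyclo[3.3.1]nonane | B1(CC/C(C)=C/CC/C(C)=C/CC/C(C)=C/Cc2c(C)c(OC)c3c(C)cccc3c2OC)C4CCCC1CCC4 | intermediate (not isolated)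
24 | 2-[(2E,6E,10E,14E,18E)-3,7,11,15,19,23-hexamethyltetracosa-2,6,10,14,18,22-hexaen-1-yl]-1,4-dimethoxy-3,5-dimethylnaphthalene | CC(C)=CCC/C(C)=C/CC/C(C)=C/CC/C(C)=C/CC/C(C)=C/CC/C(C)=C/Cc1c(C)c(OC)c2c(C)cccc2c1OC | intermediate
25 | 2-[(2E,6E,10E,14E,18E)-3,7,11,15,19,23-hexamethyltetracosa-2,6,10,14,18,22-hexaen-1-yl]-3,5-dimethylnaphthalene-1,4-dione | CC(C)=CCC/C(C)=C/CC/C(C)=C/CC/C(C)=C/CC/C(C)=C/CC/C(C)=C/CC1=C(C)C(=O)c2c(C)cccc2C1=O | target

**Count**

Total steps: 11. Longest linear sequence: 9 steps (steps 1, 2, 3, 4, 5, 6, 7, 10, 11); steps 8 and 9 make the second fragment.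

**Steps most likely to fail, with fallbacks**

1. Step 10. The transfer of the hindered primary alkyl group from boron to the trisubstituted alkenylpalladium iodide may be slow, so that protodeboronation, β-hydride elimination with alkene isomerisation, or reduction of the iodide compete. The fallback sets out from 15 and comes back at 24, forming the same bond by a Negishi alkyl–alkenyl coupling. Diene 15 is hydroborated with 9-BBN as before (alkylborane 23) and oxidised with NaOH/H2O2 to (3E,7E,11E)-13-(1,4-dimethoxy-3,5-dimethylnaphthalen-2-yl)-3,7,11-trimethyltrideca-3,7,11-trien-1-ol F1. I2, PPh3 and imidazole in CH2Cl2 should convert it into 2-[(2E,6E,10E)-13-iodo-3,7,11-trimethyltrideca-2,6,10-trien-1-yl]-1,4-dimethoxy-3,5-dimethylnaphthalene F2. Zinc dust (activated with a little I2) in N,N-dimethylacetamide at 40 °C should insert to give [(3E,7E,11E)-13-(1,4-dimethoxy-3,5-dimethylnaphthalen-2-yl)-3,7,11-trimethyltrideca-3,7,11-trien-1-yl]zinc iodide F3. This more nucleophilic homoallylzinc reagent is then coupled with 22 under Pd(PPh3)4 (zerovalent palladium) in THF/N,N-dimethylacetamide at rt to give 24.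

2. Step 2. The weakly polarised piperylene may add with poor regiocontrol, or partly to the methyl-bearing double bond. In addition, hydrogen exchange between dihydroquinone 5 and diol 6 during the isomerisation may divert part of the material to the quinone level and to an over-reduced level. The fallback sets out from 2 and comes back at 6. It uses a strongly polarised diene whose adduct aromatises by elimination instead of isomerisation, then turns the oxygen into the methyl group. Quinone 2 is treated with [(1-methoxybuta-1,3-dien-1-yl)oxy]trimethylsilane (CH2Cl2, −30 °C → rt, then silica gel). Its nucleophilic CH2 terminus should add only to the unbrominated CH, and ring closure on the C–Br carbon with loss of HBr, methanol and the silyl group should give 8-hydroxy-2-methylnaphthalene-1,4-dione F4. Tf2O and pyridine in CH2Cl2 at 0 °C give 7-methyl-5,8-dioxo-5,8-dihydronaphthalen-1-yl trifluoromethanesulfonate F5. Stille methylation (SnMe4, PdCl2(PPh3)2, LiCl, DMF, 90 °C) then gives 2,8-dimethylnaphthalene-1,4-dione F6. Reduction with aqueous Na2S2O4 in Et2O under argon gives 6.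

3. Step 6. The ene reaction with SeO2 may not discriminate well enough between the three trisubstituted double bonds of a late intermediate, or may stall or over-oxidise. The fallback sets out from 12 and comes back at 13, which is then oxidised with MnO2 to 14 as in the second stage of step 6; it replaces the C–H oxidation by cleavage and olefination. N-Bromosuccinimide in THF/H2O at 0 °C should give the terminal bromohydrin (6E,10E)-3-bromo-12-(1,4-dimethoxy-3,5-dimethylnaphthalen-2-yl)-2,6,10-trimethyldodeca-6,10-dien-2-ol F7. K2CO3 in MeOH closes it to the epoxide 2-[(2E,6E)-9-(3,3-dimethyloxiran-2-yl)-3,7-dimethylnona-2,6-dien-1-yl]-1,4-dimethoxy-3,5-dimethylnaphthalene F8. H5IO6 in THF/H2O cleaves it to (4E,8E)-10-(1,4-dimethoxy-3,5-dimethylnaphthalen-2-yl)-4,8-dimethyldeca-4,8-dienal F9. Horner–Wadsworth–Emmons olefination with triethyl 2-phosphonopropionate and NaH in THF should give, E-selectively, ethyl (2E,6E,10E)-12-(1,4-dimethoxy-3,5-dimethylnaphthalen-2-yl)-2,6,10-trimethyldodeca-2,6,10-trienoate F10. Reduction with i-Bu2AlH in CH2Cl2 at −78 °C gives 13.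

Further compounds
F1 | step 10 | (3E,7E,11E)-13-(1,4-dimethoxy-3,5-dimethylnaphthalen-2-yl)-3,7,11-trimethyltrideca-3,7,11-trien-1-ol | OCC/C(C)=C/CC/C(C)=C/CC/C(C)=C/Cc1c(C)c(OC)c2c(C)cccc2c1OC
F2 | step 10 | 2-[(2E,6E,10E)-13-iodo-3,7,11-trimethyltrideca-2,6,10-trien-1-yl]-1,4-dimethoxy-3,5-dimethylnaphthalene | ICC/C(C)=C/CC/C(C)=C/CC/C(C)=C/Cc1c(C)c(OC)c2c(C)cccc2c1OC
F3 | step 10 | [(3E,7E,11E)-13-(1,4-dimethoxy-3,5-dimethylnaphthalen-2-yl)-3,7,11-trimethyltrideca-3,7,11-trien-1-yl]zinc iodide | I[Zn]CC/C(C)=C/CC/C(C)=C/CC/C(C)=C/Cc1c(C)c(OC)c2c(C)cccc2c1OC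
F4 | step 2 | 8-hydroxy-2-methylnaphthalene-1,4-dione | CC1=CC(=O)c2cccc(O)c2C1=O
F5 | step 2 | 7-methyl-5,8-dioxo-5,8-dihydronaphthalen-1-yl trifluoromethanesulfonate | CC1=CC(=O)c2cccc(OS(=O)(=O)C(F)(F)F)c2C1=O
F6 | step 2 | 2,8-dimethylnaphthalene-1,4-dione | CC1=CC(=O)c2cccc(C)c2C1=O
F7 | step 6 | (6E,10E)-3-bromo-12-(1,4-dimethoxy-3,5-dimethylnaphthalen-2-yl)-2,6,10-trimethyldodeca-6,10-dien-2-ol (racemic) | CC(C)(O)C(Br)CC/C(C)=C/CC/C(C)=C/Cc1c(C)c(OC)c2c(C)cccc2c1OC
F8 | step 6 | 2-[(2E,6E)-9-(3,3-dimethyloxiran-2-yl)-3,7-dimethylnona-2,6-dien-1-yl]-1,4-dimethoxy-3,5-dimethylnaphthalene (racemic) | CC1(C)OC1CC/C(C)=C/CC/C(C)=C/Cc1c(C)c(OC)c2c(C)cccc2c1OC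
F9 | step 6 | (4E,8E)-10-(1,4-dimethoxy-3,5-dimethylnaphthalen-2-yl)-4,8-dimethyldeca-4,8-dienal | O=CCC/C(C)=C/CC/C(C)=C/Cc1c(C)c(OC)c2c(C)cccc2c1OC
F10 | step 6 | ethyl (2E,6E,10E)-12-(1,4-dimethoxy-3,5-dimethylnaphthalen-2-yl)-2,6,10-trimethyldodeca-2,6,10-trienoate | CCOC(=O)/C(C)=C/CC/C(C)=C/CC/C(C)=C/Cc1c(C)c(OC)c2c(C)cccc2c1OC
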